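## Retrosynthetic overview

1. The C9=C10 (E) alkene is cut by cross-metathesis, giving a vinyl-substituted oxolane–lactone and 3-[(3E)-4-methylhepta-3,6-dienyl]furan.
2. The oxolane–lactone comes from an acyclic 2,3-epoxy tosylate plus the acetic acid dianion in one anionic cascade: the C8 alkoxide closes the oxolane at C5 (inversion), the epoxide is relayed to C3–C4, the C2–C3 bond forms and the γ-lactone closes. Ring order: oxolane first, lactone second; the furan is bought.
3. The epoxy tosylate comes from (R)-linalool (C8 from the chiral pool) by E-selective allylic oxidation and Sharpless epoxidation (sets C4 and C5).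
4. The furyl diene comes from 3-bromofuran and an (E)-homoallylic bromide, itself from 2,3-dihydrofuran by allylation and stereoretentive Ni-catalysed ring opening with MeMgBr (sets C12=C13).

Numbering used in the explanations: C1 lactone carbonyl, C4 lactone quaternary carbon, C5 oxolane CH, C8 oxolane quaternary carbon, C9=C10 and C12=C13 the two chain alkenes.

Assumption: commercial (R)-(−)-linalool is taken as enantiopure (in practice ≥95% ee), and a one-pot sequence without isolation counts as one step.

## Route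

Step 1
Reactants: 1 (R)-(−)-linalool, (3R)-3,7-dimethylocta-1,6-dien-3-ol
Product: 2 (2E,6R)-2,6-dimethylocta-2,7-diene-1,6-diol
Conditions: SeO2 (0.2 equiv), t-BuOOH (2.5 equiv), salicylic acid (0.1 equiv), CH2Cl2, rt
Reagents that add atoms: tert-butyl hydroperoxide, CC(C)(C)OO (the oxygen atom, relayed by catalytic SeO2)
Why: Sharpless–Umbreit SeO2/t-BuOOH allylic oxidation (ene reaction, then [2,3]-sigmatropic shift) hydroxylates only the (E)-methyl group of the electron-rich trisubstituted alkene, leaving the vinyl carbinol and the C8 stereocentre untouched; no new stereocentre.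

Step 2
Reactants: 2 (2E,6R)-2,6-dimethylocta-2,7-diene-1,6-diol
Product: 4 [(2S,3S)-3-[(3R)-3-hydroxy-3-methylpent-4-en-1-yl]-2-methyloxiran-2-yl]methyl 4-methylbenzenesulfonate, via epoxy alcohol 3 (not isolated)
Conditions: Ti(Oi-Pr)4 (10 mol%), L-(+)-DET (12 mol%), t-BuOOH (2 equiv), 4 Å MS, CH2Cl2, −25 °C; then P(OMe)3; then TsCl, Et3N, DMAP (cat.), −20→0 °C
Reagents that add atoms: tert-butyl hydroperoxide, CC(C)(C)OO; p-toluenesulfonyl chloride, Cc1ccc(cc1)S(=O)(=O)Cl
Why: Katsuki–Sharpless asymmetric epoxidation is directed by the primary allylic hydroxyl (the tertiary vinyl carbinol is a far slower substrate) and with natural L-(+)-DET gives the (2S,3S)-epoxide of this (E)-2-methylalk-2-en-1-ol, setting C4 and C5 under reagent control remote from C8; Sharpless in situ derivatisation then sulfonylates only the primary alcohol.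

Step 3
Reactants: 4 [(2S,3S)-3-[(3R)-3-hydroxy-3-methylpent-4-en-1-yl]-2-methyloxiran-2-yl]methyl 4-methylbenzenesulfonate
Product: 7 (5S)-5-[(2R,5R)-5-ethenyl-5-methyloxolan-2-yl]-5-methyloxolan-2-one, via oxolanyl epoxide 5 (not isolated), via hydroxy acid 6 (not isolated)
Conditions: LiCH2CO2Li (5 equiv; from AcOH + 2 LDA, THF–DMPU, 0→45 °C), add 4 at −20 °C, then 50 °C; then 1 M HCl, rt
Reagents that add atoms: dilithioacetate, [Li]CC(=O)O[Li] (made in the flask from acetic acid, CC(=O)O, and LDA)
Why: Proposed new method: the dianion first deprotonates the tertiary alcohol, whose alkoxide opens the epoxide 5-exo at C5 with inversion (C5 becomes R), the released C4 alkoxide displaces the neighbouring tosylate (3-exo-tet) to give terminal epoxide 5, the acetate dianion opens 5 at its CH2 end and acidification lactonises hydroxy acid 6, so C4 keeps its oxygen and configuration throughout (5S in the lactone); the closest known reactions are the anionic epoxide relay of 2,3-epoxy sulfonates carrying a pendant hydroxyl and the Creger dilithioacetate opening of epoxides to γ-lactones, and direct C-alkylation at the tosylate carbon would converge on the same product.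

Step 4
Reactants: 8 2,3-dihydrofuran
Product: 10 5-(prop-2-en-1-yl)-2,3-dihydrofuran, via 5-lithio-2,3-dihydrofuran 9 (not isolated)
Conditions: t-BuLi (1.0 equiv), THF–pentane, −78→0 °C; then allyl bromide, −78 °C→rt
Reagents that add atoms: allyl bromide, C=CCBr
Why: α-Lithiation of the cyclic enol ether gives vinyllithium 9, which is alkylated by allyl bromide in an SN2 reaction; no stereochemical issue.

Step 5
Reactants: 10 5-(prop-2-en-1-yl)-2,3-dihydrofuran
Product: 11 (3E)-4-methylhepta-3,6-dien-1-ol
Conditions: MeMgBr (3 equiv), NiCl2(PPh3)2 (5 mol%), PhMe–Et2O, 70 °C; H2O work-up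
Reagents that add atoms: methylmagnesium bromide, C[Mg]Br
Why: Wenkert–Kocienski nickel-catalysed Grignard coupling replaces the enol-ether C–O bond by C–CH3 with retention of alkene geometry, so the methyl group ends up cis to the hydroxyethyl arm and the (E)-trisubstituted C12=C13 alkene is dictated by the ring.

Step 6
Reactants: 11 (3E)-4-methylhepta-3,6-dien-1-ol
Product: 12 (4E)-7-bromo-4-methylhepta-1,4-diene
Conditions: CBr4, PPh3, CH2Cl2, 0 °C
Reagents that add atoms: carbon tetrabromide, BrC(Br)(Br)Br
Why: Appel bromination converts the primary alcohol under neutral conditions and leaves the skipped diene and its geometry untouched.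

Step 7
Reactants: 12 (4E)-7-bromo-4-methylhepta-1,4-diene; 13 3-bromofuran
Product: 15 3-[(3E)-4-methylhepta-3,6-dien-1-yl]furan, via Grignard reagent 14 (not isolated)
Conditions: Mg, THF, rt; then 13, NiCl2(dppp) (3 mol%), Et2O–THF, 0 °C→rt
Reagents that add atoms: none
Why: Kumada–Corriu coupling of the primary alkyl Grignard reagent with 3-bromofuran under NiCl2(dppp) forms the sp3–sp2 bond without β-hydride elimination or loss of alkene geometry.

Step 8
Reactants: 7 (5S)-5-[(2R,5R)-5-ethenyl-5-methyloxolan-2-yl]-5-methyloxolan-2-one; 15 3-[(3E)-4-methylhepta-3,6-dien-1-yl]furan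
Product: 16 (5S)-5-[(2R,5R)-5-[(1E,4E)-7-(furan-3-yl)-4-methylhepta-1,4-dien-1-yl]-5-methyloxolan-2-yl]-5-methyloxolan-2-one
Conditions: Hoveyda–Grubbs II (10 mol%), 1,4-benzoquinone (20 mol%), CH2Cl2, 40 °C; 7 (1.5 equiv), 15 added in portions
Reagents that add atoms: none
Why: Olefin cross-metathesis between a type III olefin (vinyl on a quaternary carbon, no homodimer) and a type I terminal olefin gives the hetero-coupled disubstituted alkene, E because of the quaternary neighbour, while the trisubstituted alkene, furan and lactone are spectators and no stereocentre is touched.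

## Compound list

1 | (R)-(−)-linalool, (3R)-3,7-dimethylocta-1,6-dien-3-ol | C=C[C@](C)(O)CCC=C(C)C | starting material
2 | (2E,6R)-2,6-dimethylocta-2,7-diene-1,6-diol | C=C[C@](C)(O)CC/C=C(\C)CO | intermediate
3 | [(2S,3S)-3-[(3R)-3-hydroxy-3-methylpent-4-en-1-yl]-2-methyloxiran-2-yl]methanol | C=C[C@](C)(O)CC[C@@H]1O[C@@]1(C)CO | intermediate
4 | [(2S,3S)-3-[(3R)-3-hydroxy-3-methylpent-4-en-1-yl]-2-methyloxiran-2-yl]methyl 4-methylbenzenesulfonate | C=C[C@](C)(O)CC[C@@H]1O[C@@]1(C)COS(=O)(=O)c2ccc(C)cc2 | intermediate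
5 | (2R,5R)-2-ethenyl-2-methyl-5-[(2S)-2-methyloxiran-2-yl]oxolane | C=C[C@@]1(C)CC[C@H]([C@]2(C)CO2)O1 | intermediate
6 | (4S)-4-[(2R,5R)-5-ethenyl-5-methyloxolan-2-yl]-4-hydroxypentanoic acid | C=C[C@@]1(C)CC[C@H]([C@@](C)(O)CCC(=O)O)O1 | intermediate
7 | (5S)-5-[(2R,5R)-5-ethenyl-5-methyloxolan-2-yl]-5-methyloxolan-2-one | C=C[C@@]1(C)CC[C@H]([C@]2(C)CCC(=O)O2)O1 | intermediate
8 | 2,3-dihydrofuran | C1CC=CO1 | starting material
9 | 5-lithio-2,3-dihydrofuran | [Li]C1=CCCO1 | intermediate
10 | 5-(prop-2-en-1-yl)-2,3-dihydrofuran | C=CCC1=CCCO1 | intermediate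
11 | (3E)-4-methylhepta-3,6-dien-1-ol | C=CC/C(C)=C/CCO | intermediate
12 | (4E)-7-bromo-4-methylhepta-1,4-diene | C=CC/C(C)=C/CCBr | intermediate
13 | 3-bromofuran | Brc1ccoc1 | starting material
14 | [(3E)-4-methylhepta-3,6-dien-1-yl]magnesium bromide | C=CC/C(C)=C/CC[Mg]Br | intermediate
15 | 3-[(3E)-4-methylhepta-3,6-dien-1-yl]furan | C=CC/C(C)=C/CCc1ccoc1 | intermediate
16 | (5S)-5-[(2R,5R)-5-[(1E,4E)-7-(furan-3-yl)-4-methylhepta-1,4-dien-1-yl]-5-methyloxolan-2-yl]-5-methyloxolan-2-one | C/C(=C\CCc1ccoc1)C/C=C/[C@@]1(C)CC[C@H]([C@]2(C)CCC(=O)O2)O1 | target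

## Step count and risks

Total steps: 8. Longest linear sequence: 5 (steps 4, 5, 6, 7, 8); the linalool branch is 4 (steps 1, 2, 3, 8).

The three steps most likely to fail:

**Step 2.** The epoxy alcohol 3 may cyclise early (Ti-assisted attack of the tertiary hydroxyl on the epoxide) before or during tosylation, so that 4 is not obtained cleanly. The fallback sets out from 2 and accepts that ring closure. The same Sharpless epoxidation is followed by CSA, which closes the oxolane at C5 with inversion and gives (2S)-2-[(2R,5R)-5-ethenyl-5-methyloxolan-2-yl]propane-1,2-diol F1. Selective tosylation of the primary hydroxyl (TsCl, pyridine, 0 °C) gives (2S)-2-[(2R,5R)-5-ethenyl-5-methyloxolan-2-yl]-2-hydroxypropyl 4-methylbenzenesulfonate F2. Base (K2CO3, MeOH, or the base of step 3) closes F2 to epoxide 5, where the route is rejoined; 5 then goes on to 7 under the step 3 conditions. The rings then form in separate operations.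

**Step 3.** The strongly basic dianion may attack the sulfonyl sulfur or isomerise the epoxide before the lithium alkoxide has cyclised, or the opening of hindered epoxide 5 may stall. The fallback sets out from 2 and builds the carbon chain before the oxidation. MsCl/Et3N then LiBr gives (3R,6E)-8-bromo-3,7-dimethylocta-1,6-dien-3-ol F3. Alkylation with the lithium enolate of tert-butyl acetate (THF, −78 °C) gives tert-butyl (4E,8R)-8-hydroxy-4,8-dimethyldeca-4,9-dienoate F4. Shi epoxidation with the enantiomeric (L-fructose-type, from L-sorbose) ketone and Oxone gives tert-butyl 3-[(2S,3S)-3-[(3R)-3-hydroxy-3-methylpent-4-en-1-yl]-2-methyloxiran-2-yl]propanoate F5. CSA, then brief TFA, closes the oxolane (inversion at C5) and lactonises the freed tertiary alcohol, rejoining the route at 7.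

**Step 8.** The vinyl group on the quaternary oxolane carbon may be too hindered for efficient cross-metathesis, and Ru–H species may isomerise the skipped diene. The fallback sets out from 4 and changes the order of events. Cross-metathesis of 4 with 15 (Hoveyda–Grubbs II, CH2Cl2, 40 °C) is done while the tertiary allylic hydroxyl is still free, which makes the vinyl group a more reactive, hydroxyl-assisted partner. This gives [(2S,3S)-3-[(3R,4E,7E)-10-(furan-3-yl)-3-hydroxy-3,7-dimethyldeca-4,7-dien-1-yl]-2-methyloxiran-2-yl]methyl 4-methylbenzenesulfonate F6. The step 3 cascade is then run on F6 as the last step and rejoins the route at 16.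

## Further compounds

F1 | step 2 | (2S)-2-[(2R,5R)-5-ethenyl-5-methyloxolan-2-yl]propane-1,2-diol | C=C[C@@]1(C)CC[C@H]([C@@](C)(O)CO)O1
F2 | step 2 | (2S)-2-[(2R,5R)-5-ethenyl-5-methyloxolan-2-yl]-2-hydroxypropyl 4-methylbenzenesulfonate | C=C[C@@]1(C)CC[C@H]([C@@](C)(O)COS(=O)(=O)c2ccc(C)cc2)O1
F3 | step 3 | (3R,6E)-8-bromo-3,7-dimethylocta-1,6-dien-3-ol | C=C[C@](C)(O)CC/C=C(\C)CBr
F4 | step 3 | tert-butyl (4E,8R)-8-hydroxy-4,8-dimethyldeca-4,9-dienoate | C=C[C@](C)(O)CC/C=C(\C)CCC(=O)OC(C)(C)C
F5 | step 3 | tert-butyl 3-[(2S,3S)-3-[(3R)-3-hydroxy-3-methylpent-4-en-1-yl]-2-methyloxiran-2-yl]propanoate | C=C[C@](C)(O)CC[C@@H]1O[C@@]1(C)CCC(=O)OC(C)(C)C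
F6 | step 8 | [(2S,3S)-3-[(3R,4E,7E)-10-(furan-3-yl)-3-hydroxy-3,7-dimethyldeca-4,7-dien-1-yl]-2-methyloxiran-2-yl]methyl 4-methylbenzenesulfonate | C/C(=C\CCc1ccoc1)C/C=C/[C@](C)(O)CC[C@@H]1O[C@@]1(C)COS(=O)(=O)c2ccc(C)cc2
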